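**Plan**
- Numbering: ring atoms as in hexahydro-1H-indene-4-carboxylic acid (C1 Me, C2 C=O, C3 Et, C4 Et/CO2H, C5 Et/styryl, C6=C7 with Me on C7). Chain atoms of the acyclic ester count from the ester carbon; chain C2/C3/C4/C5/C6/C7/C8/C9/C10 become ring C4/C3a/C3/C2/C1/C7a/C7/C6/C5.
- Retrosynthesis: the ring C2 ketone is taken back to a silyl-protected carbinol (temporary sp3 oxidation level). Bonds C4–C5 and C3a–C7a are then cut together by an intramolecular Diels–Alder transform. The enabling feature is the cyclohexene ring C3a–C4–C5–C6=C7–C7a, which carries the carboxyl on C4 (dienophile activator) and is bridged at C3a/C7a by the three-atom unit C3–C2–C1 (the tether, which becomes the cyclopentane ring).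
- The acyclic tetraenoate 20 is cut at chain C11=C12, C9=C10 and C7=C8 (three carbonyl olefinations) and at chain C4–C5 (vinylogous Mukaiyama aldol), leading to Roche ester 1, acid 4, auxiliary 5, ylides 15 and 17 and phosphonate 19.
- Forward: the aldol joins chain C1–C4 (dienophile included) to chain C5–C7; three olefinations grow the diene outward; step 13 closes the six-membered and the five-membered ring at once; desilylation and oxidation finish.
- Stereochemistry: ring C1 comes from 1; ring C3 (and the temporary C2 carbinol) from the auxiliary-controlled, Felkin-matched aldol; C3a, C4, C5 and C7a from the cycloaddition (alkene geometry, ester endo, allylic 1,3-strain at ring C1 and C3).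

Key step: step 13

Remark: acid 4 and ylide 17 are taken as purchasable, 4 as the pure E isomer; the configuration of the temporary carbinol (ring C2) is erased in the last step and is chosen only for ease of synthesis.

Step 1
Reactants: 1 methyl (S)-3-hydroxy-2-methylpropanoate
Product: 2 methyl (S)-3-((tert-butyldimethylsilyl)oxy)-2-methylpropanoate
Conditions: TBSCl, imidazole, CH2Cl2, 0 °C to rt
Reagents that add atoms: tert-butyldimethylsilyl chloride, CC(C)(C)[Si](C)(C)Cl
Why: Standard silyl ether protection of the primary alcohol; the stereocentre (future ring C1) is not involved.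

Step 2
Reactants: 2 methyl (S)-3-((tert-butyldimethylsilyl)oxy)-2-methylpropanoate
Product: 3 (S)-3-((tert-butyldimethylsilyl)oxy)-2-methylpropanal
Conditions: i-Bu2AlH (1.05 equiv), CH2Cl2, −78 °C; MeOH, then aq. KNaC4H4O6 (potassium sodium tartrate)
Reagents that add atoms: none
Why: Partial ester reduction with i-Bu2AlH, whose tetrahedral aluminium hemiacetal is stable at −78 °C and collapses only on work-up, should give the aldehyde, which is used at once because its α-stereocentre is labile.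

Step 3
Reactants: 4 (E)-2-ethylhex-2-enoic acid, 5 (S)-4-isopropyloxazolidin-2-one
Product: 7 (S)-3-((E)-2-ethylhex-2-enoyl)-4-isopropyloxazolidin-2-one, via (E)-2-ethylhex-2-enoic pivalic anhydride 6 (not isolated)
Conditions: 4, t-BuCOCl, Et3N, THF, −20 °C; then LiCl, 5, rt
Reagents that add atoms: none
Why: N-Acylation of the oxazolidinone through the mixed pivalic anhydride, which should be attacked at the less hindered enoyl carbonyl.

Step 4
Reactants: 7 (S)-3-((E)-2-ethylhex-2-enoyl)-4-isopropyloxazolidin-2-one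
Product: 9 (S)-3-[(1E,3E)-1-((tert-butyldimethylsilyl)oxy)-2-ethylhexa-1,3-dien-1-yl]-4-isopropyloxazolidin-2-one, via sodium dienolate 8 (not isolated)
Conditions: NaN(SiMe3)2, THF, −78 °C; then TBSCl, −78 °C
Reagents that add atoms: tert-butyldimethylsilyl chloride, CC(C)(C)[Si](C)(C)Cl
Why: γ-Deprotonation of the enoyl imide (the only site giving a carbonyl-conjugated anion) and O-silylation should give the (1E,3E)-vinylketene silyl N,O-acetal with the oxazolidinone cis to the vinyl group.

Step 5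
Reactants: 3 (S)-3-((tert-butyldimethylsilyl)oxy)-2-methylpropanal, 9 (S)-3-[(1E,3E)-1-((tert-butyldimethylsilyl)oxy)-2-ethylhexa-1,3-dien-1-yl]-4-isopropyloxazolidin-2-one
Product: 10 (S)-3-[(2E,4S,5S,6S)-7-((tert-butyldimethylsilyl)oxy)-2,4-diethyl-5-hydroxy-6-methylhept-2-enoyl]-4-isopropyloxazolidin-2-one
Conditions: TiCl4 (1.0 equiv), CH2Cl2, −78 °C; aq. NaHCO3
Reagents that add atoms: none
Why: Vinylogous Mukaiyama aldol reaction of a chiral vinylketene silyl N,O-acetal, in which the TiCl4-activated aldehyde should add at the γ-carbon through an open transition state on the dienol face not covered by the isopropyl group of the perpendicular oxazolidinone, setting chain C4 (S) and the anti C4/C5 relationship, while Felkin–Anh addition to the non-chelating α-methyl aldehyde calls for the same C5 configuration (matched case).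

Step 6
Reactants: 10 (S)-3-[(2E,4S,5S,6S)-7-((tert-butyldimethylsilyl)oxy)-2,4-diethyl-5-hydroxy-6-methylhept-2-enoyl]-4-isopropyloxazolidin-2-one
Product: 11 (S)-3-[(2E,4S,5S,6S)-5,7-bis((tert-butyldimethylsilyl)oxy)-2,4-diethyl-6-methylhept-2-enoyl]-4-isopropyloxazolidin-2-one
Conditions: TBSOTf, 2,6-lutidine, CH2Cl2, 0 °C
Reagents that add atoms: tert-butyldimethylsilyl trifluoromethanesulfonate, CC(C)(C)[Si](C)(C)OS(=O)(=O)C(F)(F)F
Why: Silylation of the hindered secondary carbinol with the silyl triflate; this oxygen is kept as an sp3 placeholder for the ring C2 ketone so that chain C4 and C6 can neither epimerise nor conjugate.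

Step 7
Reactants: 11 (S)-3-[(2E,4S,5S,6S)-5,7-bis((tert-butyldimethylsilyl)oxy)-2,4-diethyl-6-methylhept-2-enoyl]-4-isopropyloxazolidin-2-one
Product: 12 2-(trimethylsilyl)ethyl (2E,4S,5S,6S)-5,7-bis((tert-butyldimethylsilyl)oxy)-2,4-diethyl-6-methylhept-2-enoate
Conditions: Me3SiCH2CH2OH, n-BuLi, THF, −20 °C; then 11, −20 to 0 °C; aq. NH4Cl
Reagents that add atoms: 2-(trimethylsilyl)ethanol, C[Si](C)(C)CCO
Why: Transesterification of the N-acyl oxazolidinone with a lithium alkoxide (attack at the twisted, ketone-like exocyclic carbonyl) should release the auxiliary and install an ester that is later cleaved by fluoride at silicon and not at the hindered carbonyl.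

Step 8
Reactants: 12 2-(trimethylsilyl)ethyl (2E,4S,5S,6S)-5,7-bis((tert-butyldimethylsilyl)oxy)-2,4-diethyl-6-methylhept-2-enoate
Product: 13 2-(trimethylsilyl)ethyl (2E,4S,5S,6S)-5-((tert-butyldimethylsilyl)oxy)-2,4-diethyl-7-hydroxy-6-methylhept-2-enoate
Conditions: camphorsulfonic acid (0.1 equiv), MeOH/CH2Cl2, 0 °C
Reagents that add atoms: none
Why: Acid-catalysed methanolysis should cleave the primary silyl ether and leave the secondary one, which is flanked by two branched carbons (selective desilylation on steric grounds).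

Step 9
Reactants: 13 2-(trimethylsilyl)ethyl (2E,4S,5S,6S)-5-((tert-butyldimethylsilyl)oxy)-2,4-diethyl-7-hydroxy-6-methylhept-2-enoate
Product: 14 2-(trimethylsilyl)ethyl (2E,4S,5S,6R)-5-((tert-butyldimethylsilyl)oxy)-2,4-diethyl-6-methyl-7-oxohept-2-enoate
Conditions: Dess–Martin periodinane, CH2Cl2, 0 °C to rt
Reagents that add atoms: none
Why: Dess–Martin oxidation under near-neutral conditions should give the α-chiral aldehyde without epimerisation; it is taken on crude.

Step 10
Reactants: 14 2-(trimethylsilyl)ethyl (2E,4S,5S,6R)-5-((tert-butyldimethylsilyl)oxy)-2,4-diethyl-6-methyl-7-oxohept-2-enoate, 15 2-(triphenylphosphoranylidene)propanal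
Product: 16 2-(trimethylsilyl)ethyl (2E,4S,5R,6S,7E)-5-((tert-butyldimethylsilyl)oxy)-2,4-diethyl-6,8-dimethyl-9-oxonona-2,7-dienoate
Conditions: toluene, 85 °C
Reagents that add atoms: none
Why: Wittig reaction with a formyl-stabilised ylide, which is E-selective and too weakly basic to epimerise the α-stereocentre, should give the (E)-2-methyl enal (chain C7=C8).

Step 11
Reactants: 16 2-(trimethylsilyl)ethyl (2E,4S,5R,6S,7E)-5-((tert-butyldimethylsilyl)oxy)-2,4-diethyl-6,8-dimethyl-9-oxonona-2,7-dienoate, 17 2-(triphenylphosphoranylidene)butanal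
Product: 18 2-(trimethylsilyl)ethyl (2E,4S,5R,6S,7E,9E)-5-((tert-butyldimethylsilyl)oxy)-2,4,10-triethyl-6,8-dimethyl-11-oxoundeca-2,7,9-trienoate
Conditions: toluene, BHT, 105 °C
Reagents that add atoms: none
Why: A second Wittig homologation with the ethyl-substituted formyl ylide should give the (E,E)-dienal; this electron-poor diene is not expected to add to the electron-poor enoate at this temperature.

Step 12
Reactants: 18 2-(trimethylsilyl)ethyl (2E,4S,5R,6S,7E,9E)-5-((tert-butyldimethylsilyl)oxy)-2,4,10-triethyl-6,8-dimethyl-11-oxoundeca-2,7,9-trienoate, 19 diethyl benzylphosphonate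
Product: 20 2-(trimethylsilyl)ethyl (2E,4S,5R,6S,7E,9E,11E)-5-((tert-butyldimethylsilyl)oxy)-2,4,10-triethyl-6,8-dimethyl-12-phenyldodeca-2,7,9,11-tetraenoate
Conditions: 19, NaH, THF, 0 °C; then 18, −78 to 0 °C
Reagents that add atoms: none
Why: Horner–Wadsworth–Emmons olefination with the benzylphosphonate anion should give the E-styryl unit and complete the electron-rich triene; adding the aldehyde to the preformed anion in the cold avoids γ-deprotonation of the enoate.

Step 13
Reactants: 20 2-(trimethylsilyl)ethyl (2E,4S,5R,6S,7E,9E,11E)-5-((tert-butyldimethylsilyl)oxy)-2,4,10-triethyl-6,8-dimethyl-12-phenyldodeca-2,7,9,11-tetraenoate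
Product: 21 2-(trimethylsilyl)ethyl (1S,2R,3S,3aR,4R,5S,7aR)-2-((tert-butyldimethylsilyl)oxy)-3,4,5-triethyl-1,7-dimethyl-5-[(E)-2-phenylethenyl]-2,3,3a,4,5,7a-hexahydro-1H-indene-4-carboxylate
Conditions: toluene (0.01 M), BHT, 80 °C
Reagents that add atoms: none
Why: Thermal intramolecular Diels–Alder reaction in which the diene chain C7=C8–C9=C10 and the ester-activated dienophile chain C2=C3 combine in a concerted, asynchronous, suprafacial [4+2] cycloaddition that forms ring bonds C4–C5 (chain C2–C10, joining the two future quaternary carbons) and C3a–C7a (chain C3–C7). The closest known reaction type is the cyclisation of (2E,7E,9E)-deca-2,7,9-trienoates to trans-fused hexahydroindenes. The cyclohexene ring is closed by the [4+2] event itself, and the cyclopentane ring closes at the same moment as a fused five-membered ring because the three-atom bridge chain C4–C5–C6 links the dienophile and diene termini. At ring C4 and C5 the cis ethyl groups and the carboxyl cis to the styryl group follow from the E geometry of dienophile and diene together with endo placement of the ester, the trans ring fusion at C3a/C7a follows from that same transition state (ester under the diene, tether exo), and the absolute sense at all four new centres is set by the two existing allylic stereocentres, whose C–H bonds eclipse the neighbouring trisubstituted alkene (allylic 1,3-strain against the dienophile α-ethyl and the diene methyl). The step needs endo over exo selectivity, one diene face, and reaction of the inner diene and not the styryl-terminated one; the substrate secures these through the ester/α-ethyl differentiation of the dienophile, through the cooperating ethyl- and methyl-bearing centres that each allow only one low-strain approach, and through the tether length, which permits only the five-membered bridging mode.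

Step 14
Reactants: 21 2-(trimethylsilyl)ethyl (1S,2R,3S,3aR,4R,5S,7aR)-2-((tert-butyldimethylsilyl)oxy)-3,4,5-triethyl-1,7-dimethyl-5-[(E)-2-phenylethenyl]-2,3,3a,4,5,7a-hexahydro-1H-indene-4-carboxylate
Product: 22 (1S,2R,3S,3aR,4R,5S,7aR)-3,4,5-triethyl-2-hydroxy-1,7-dimethyl-5-[(E)-2-phenylethenyl]-2,3,3a,4,5,7a-hexahydro-1H-indene-4-carboxylic acid
Conditions: Bu4NF (excess), THF, 0 to 45 °C; aq. NH4Cl
Reagents that add atoms: none
Why: Fluoride attacks silicon in both the silyl ether and the 2-(trimethylsilyl)ethyl ester (loss of ethene and Me3SiF), so the acid on the quaternary carbon should be freed without any attack at its shielded carbonyl.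

Step 15
Reactants: 22 (1S,2R,3S,3aR,4R,5S,7aR)-3,4,5-triethyl-2-hydroxy-1,7-dimethyl-5-[(E)-2-phenylethenyl]-2,3,3a,4,5,7a-hexahydro-1H-indene-4-carboxylic acid
Product: 23 (1S,3S,3aR,4R,5S,7aR)-3,4,5-triethyl-1,7-dimethyl-2-oxo-5-[(E)-2-phenylethenyl]-2,3,3a,4,5,7a-hexahydro-1H-indene-4-carboxylic acid
Conditions: Dess–Martin periodinane, CH2Cl2, rt
Reagents that add atoms: none
Why: Dess–Martin oxidation of the secondary carbinol should give the ketone under non-basic conditions, so the two α-stereocentres (ring C1, C3), whose substituents already lie trans to the neighbouring ring carbons, are not epimerised.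

**Compound list**
1 | methyl (S)-3-hydroxy-2-methylpropanoate | COC(=O)[C@@H](C)CO | starting material
2 | methyl (S)-3-((tert-butyldimethylsilyl)oxy)-2-methylpropanoate | COC(=O)[C@@H](C)CO[Si](C)(C)C(C)(C)C | intermediate
3 | (S)-3-((tert-butyldimethylsilyl)oxy)-2-methylpropanal | O=C[C@@H](C)CO[Si](C)(C)C(C)(C)C | intermediate
4 | (E)-2-ethylhex-2-enoic acid | CCC/C=C(\CC)C(=O)O | starting material
5 | (S)-4-isopropyloxazolidin-2-one | CC(C)[C@H]1COC(=O)N1 | starting material
6 | (E)-2-ethylhex-2-enoic pivalic anhydride | CCC/C=C(\CC)C(=O)OC(=O)C(C)(C)C | intermediate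
7 | (S)-3-((E)-2-ethylhex-2-enoyl)-4-isopropyloxazolidin-2-one | CCC/C=C(\CC)C(=O)N1[C@@H](C(C)C)COC1=O | intermediate
8 | sodium (1E,3E)-2-ethyl-1-[(S)-4-isopropyl-2-oxooxazolidin-3-yl]hexa-1,3-dien-1-olate | CC/C=C/C(CC)=C(/[O-])N1[C@@H](C(C)C)COC1=O.[Na+] | intermediate
9 | (S)-3-[(1E,3E)-1-((tert-butyldimethylsilyl)oxy)-2-ethylhexa-1,3-dien-1-yl]-4-isopropyloxazolidin-2-one | CC/C=C/C(CC)=C(/O[Si](C)(C)C(C)(C)C)N1[C@@H](C(C)C)COC1=O | intermediate
10 | (S)-3-[(2E,4S,5S,6S)-7-((tert-butyldimethylsilyl)oxy)-2,4-diethyl-5-hydroxy-6-methylhept-2-enoyl]-4-isopropyloxazolidin-2-one | CC(C)(C)[Si](C)(C)OC[C@H](C)[C@@H](O)[C@@H](CC)/C=C(\CC)C(=O)N1[C@@H](C(C)C)COC1=O | intermediate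
11 | (S)-3-[(2E,4S,5S,6S)-5,7-bis((tert-butyldimethylsilyl)oxy)-2,4-diethyl-6-methylhept-2-enoyl]-4-isopropyloxazolidin-2-one | CC(C)(C)[Si](C)(C)OC[C@H](C)[C@@H](O[Si](C)(C)C(C)(C)C)[C@@H](CC)/C=C(\CC)C(=O)N1[C@@H](C(C)C)COC1=O | intermediate
12 | 2-(trimethylsilyl)ethyl (2E,4S,5S,6S)-5,7-bis((tert-butyldimethylsilyl)oxy)-2,4-diethyl-6-methylhept-2-enoate | CC(C)(C)[Si](C)(C)OC[C@H](C)[C@@H](O[Si](C)(C)C(C)(C)C)[C@@H](CC)/C=C(\CC)C(=O)OCC[Si](C)(C)C | intermediate
13 | 2-(trimethylsilyl)ethyl (2E,4S,5S,6S)-5-((tert-butyldimethylsilyl)oxy)-2,4-diethyl-7-hydroxy-6-methylhept-2-enoate | OC[C@H](C)[C@@H](O[Si](C)(C)C(C)(C)C)[C@@H](CC)/C=C(\CC)C(=O)OCC[Si](C)(C)C | intermediate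
14 | 2-(trimethylsilyl)ethyl (2E,4S,5S,6R)-5-((tert-butyldimethylsilyl)oxy)-2,4-diethyl-6-methyl-7-oxohept-2-enoate | O=C[C@H](C)[C@@H](O[Si](C)(C)C(C)(C)C)[C@@H](CC)/C=C(\CC)C(=O)OCC[Si](C)(C)C | intermediate
15 | 2-(triphenylphosphoranylidene)propanal | CC(C=O)=P(c1ccccc1)(c1ccccc1)c1ccccc1 | starting material
16 | 2-(trimethylsilyl)ethyl (2E,4S,5R,6S,7E)-5-((tert-butyldimethylsilyl)oxy)-2,4-diethyl-6,8-dimethyl-9-oxonona-2,7-dienoate | O=C/C(C)=C/[C@H](C)[C@@H](O[Si](C)(C)C(C)(C)C)[C@@H](CC)/C=C(\CC)C(=O)OCC[Si](C)(C)C | intermediate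
17 | 2-(triphenylphosphoranylidene)butanal | CCC(C=O)=P(c1ccccc1)(c1ccccc1)c1ccccc1 | starting material
18 | 2-(trimethylsilyl)ethyl (2E,4S,5R,6S,7E,9E)-5-((tert-butyldimethylsilyl)oxy)-2,4,10-triethyl-6,8-dimethyl-11-oxoundeca-2,7,9-trienoate | O=C/C(CC)=C/C(C)=C/[C@H](C)[C@@H](O[Si](C)(C)C(C)(C)C)[C@@H](CC)/C=C(\CC)C(=O)OCC[Si](C)(C)C | intermediate
19 | diethyl benzylphosphonate | CCOP(=O)(Cc1ccccc1)OCC | starting material
20 | 2-(trimethylsilyl)ethyl (2E,4S,5R,6S,7E,9E,11E)-5-((tert-butyldimethylsilyl)oxy)-2,4,10-triethyl-6,8-dimethyl-12-phenyldodeca-2,7,9,11-tetraenoate | c1ccccc1/C=C/C(CC)=C/C(C)=C/[C@H](C)[C@@H](O[Si](C)(C)C(C)(C)C)[C@@H](CC)/C=C(\CC)C(=O)OCC[Si](C)(C)C | intermediate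
21 | 2-(trimethylsilyl)ethyl (1S,2R,3S,3aR,4R,5S,7aR)-2-((tert-butyldimethylsilyl)oxy)-3,4,5-triethyl-1,7-dimethyl-5-[(E)-2-phenylethenyl]-2,3,3a,4,5,7a-hexahydro-1H-indene-4-carboxylate (silyloxy cis to the C3 ethyl, trans to the C1 methyl) | CC[C@@H]1[C@H](O[Si](C)(C)C(C)(C)C)[C@@H](C)[C@@H]2C(C)=C[C@@](/C=C/c3ccccc3)(CC)[C@](CC)(C(=O)OCC[Si](C)(C)C)[C@H]21 | intermediate
22 | (1S,2R,3S,3aR,4R,5S,7aR)-3,4,5-triethyl-2-hydroxy-1,7-dimethyl-5-[(E)-2-phenylethenyl]-2,3,3a,4,5,7a-hexahydro-1H-indene-4-carboxylic acid | CC[C@@H]1[C@H](O)[C@@H](C)[C@@H]2C(C)=C[C@@](/C=C/c3ccccc3)(CC)[C@](CC)(C(=O)O)[C@H]21 | intermediate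
23 | (1S,3S,3aR,4R,5S,7aR)-3,4,5-triethyl-1,7-dimethyl-2-oxo-5-[(E)-2-phenylethenyl]-2,3,3a,4,5,7a-hexahydro-1H-indene-4-carboxylic acid | CC[C@@H]1C(=O)[C@@H](C)[C@@H]2C(C)=C[C@@](/C=C/c3ccccc3)(CC)[C@](CC)(C(=O)O)[C@H]21 | target

**Step count**
Total: 15 steps. Longest linear sequence: 13 steps (steps 1, 2 and 5 to 15; the branch through steps 3 and 4 is equally long).

**Steps most likely to fail**

Step 13. The thermal cycloaddition may show poor endo/exo or facial discrimination, or the triene may oligomerise before it cyclises. The fallback changes the substrate to the ketone oxidation level, so that an sp2 carbon sits in the tether and the cis ethyl/silyloxy contact is gone. It sets out from 20: global desilylation (Bu4NF, THF, 0 °C to rt) should give (2E,4S,5R,6S,7E,9E,11E)-2,4,10-triethyl-5-hydroxy-6,8-dimethyl-12-phenyldodeca-2,7,9,11-tetraenoic acid F1. Dess–Martin oxidation in the cold should give (2E,4S,6S,7E,9E,11E)-2,4,10-triethyl-6,8-dimethyl-5-oxo-12-phenyldodeca-2,7,9,11-tetraenoic acid F2, which is kept neutral and cyclised at once (toluene, rt to 40 °C). This returns to the route at 23.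

Step 11. Olefination of the hindered enal by the stabilised ylide may be too slow at a temperature the substrate tolerates, with premature cycloaddition or decomposition of the dienal on prolonged heating. The fallback builds chain C9=C10 by cross-coupling at or below room temperature. It sets out from 16: Ramirez dibromo-olefination (CBr4, PPh3, Et3N, CH2Cl2, 0 °C) should give 2-(trimethylsilyl)ethyl (2E,4S,5R,6S,7E)-10,10-dibromo-5-((tert-butyldimethylsilyl)oxy)-2,4-diethyl-6,8-dimethyldeca-2,7,9-trienoate F3. Suzuki–Miyaura coupling selective for the bromide trans to the chain ((E)-2-phenylvinylboronic acid, Pd2(dba)3, P(2-furyl)3, Cs2CO3, THF/H2O) should give 2-(trimethylsilyl)ethyl (2E,4S,5R,6S,7E,9Z,11E)-10-bromo-5-((tert-butyldimethylsilyl)oxy)-2,4-diethyl-6,8-dimethyl-12-phenyldodeca-2,7,9,11-tetraenoate F4. Negishi coupling with retention (Et2Zn, Pd(P(t-Bu)3)2, THF, 0 °C to rt) then installs the ethyl group and returns to the route at 20, passing over 18 and step 12.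

Step 5. With the ethyl-substituted dienol ether the addition may suffer from poor γ-regioselectivity or weak remote face control. The fallback makes the same stereotriad by pentenyl-metal addition and builds the enoate afterwards. It sets out from 3: Nozaki–Hiyama addition of (E)-1-bromopent-2-ene (CrCl2, THF, 0 °C; anti through the chair transition state, Felkin–Anh with respect to the α-methyl group) should give (2S,3S,4S)-1-((tert-butyldimethylsilyl)oxy)-4-ethyl-2-methylhex-5-en-3-ol F5. Silylation (TBSOTf, 2,6-lutidine) should give (2S,3S,4S)-1,3-bis((tert-butyldimethylsilyl)oxy)-4-ethyl-2-methylhex-5-ene F6. Ozonolysis (O3, CH2Cl2, −78 °C; PPh3) should give (2R,3R,4S)-3,5-bis((tert-butyldimethylsilyl)oxy)-2-ethyl-4-methylpentanal F7. Wittig reaction with ylide 17 (toluene, 80 °C) should give (2E,4S,5S,6S)-5,7-bis((tert-butyldimethylsilyl)oxy)-2,4-diethyl-6-methylhept-2-enal F8. Pinnick oxidation (NaClO2, NaH2PO4, 2-methylbut-2-ene, t-BuOH/H2O) should give (2E,4S,5S,6S)-5,7-bis((tert-butyldimethylsilyl)oxy)-2,4-diethyl-6-methylhept-2-enoic acid F9. Esterification with 2-(trimethylsilyl)ethanol (DCC, DMAP, CH2Cl2) returns to the route at 12.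

**Further compounds**
F1 | step 13 | (2E,4S,5R,6S,7E,9E,11E)-2,4,10-triethyl-5-hydroxy-6,8-dimethyl-12-phenyldodeca-2,7,9,11-tetraenoic acid | c1ccccc1/C=C/C(CC)=C/C(C)=C/[C@H](C)[C@@H](O)[C@@H](CC)/C=C(\CC)C(=O)O
F2 | step 13 | (2E,4S,6S,7E,9E,11E)-2,4,10-triethyl-6,8-dimethyl-5-oxo-12-phenyldodeca-2,7,9,11-tetraenoic acid | c1ccccc1/C=C/C(CC)=C/C(C)=C/[C@H](C)C(=O)[C@@H](CC)/C=C(\CC)C(=O)O
F3 | step 11 | 2-(trimethylsilyl)ethyl (2E,4S,5R,6S,7E)-10,10-dibromo-5-((tert-butyldimethylsilyl)oxy)-2,4-diethyl-6,8-dimethyldeca-2,7,9-trienoate | BrC(Br)=C/C(C)=C/[C@H](C)[C@@H](O[Si](C)(C)C(C)(C)C)[C@@H](CC)/C=C(\CC)C(=O)OCC[Si](C)(C)C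
F4 | step 11 | 2-(trimethylsilyl)ethyl (2E,4S,5R,6S,7E,9Z,11E)-10-bromo-5-((tert-butyldimethylsilyl)oxy)-2,4-diethyl-6,8-dimethyl-12-phenyldodeca-2,7,9,11-tetraenoate | c1ccccc1/C=C/C(Br)=C/C(C)=C/[C@H](C)[C@@H](O[Si](C)(C)C(C)(C)C)[C@@H](CC)/C=C(\CC)C(=O)OCC[Si](C)(C)C
F5 | step 5 | (2S,3S,4S)-1-((tert-butyldimethylsilyl)oxy)-4-ethyl-2-methylhex-5-en-3-ol | CC(C)(C)[Si](C)(C)OC[C@H](C)[C@@H](O)[C@@H](CC)C=C
F6 | step 5 | (2S,3S,4S)-1,3-bis((tert-butyldimethylsilyl)oxy)-4-ethyl-2-methylhex-5-ene | CC(C)(C)[Si](C)(C)OC[C@H](C)[C@@H](O[Si](C)(C)C(C)(C)C)[C@@H](CC)C=C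
F7 | step 5 | (2R,3R,4S)-3,5-bis((tert-butyldimethylsilyl)oxy)-2-ethyl-4-methylpentanal | CC(C)(C)[Si](C)(C)OC[C@H](C)[C@@H](O[Si](C)(C)C(C)(C)C)[C@@H](CC)C=O
F8 | step 5 | (2E,4S,5S,6S)-5,7-bis((tert-butyldimethylsilyl)oxy)-2,4-diethyl-6-methylhept-2-enal | CC(C)(C)[Si](C)(C)OC[C@H](C)[C@@H](O[Si](C)(C)C(C)(C)C)[C@@H](CC)/C=C(\CC)C=O
F9 | step 5 | (2E,4S,5S,6S)-5,7-bis((tert-butyldimethylsilyl)oxy)-2,4-diethyl-6-methylhept-2-enoic acid | CC(C)(C)[Si](C)(C)OC[C@H](C)[C@@H](O[Si](C)(C)C(C)(C)C)[C@@H](CC)/C=C(\CC)C(=O)O
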